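The C4–C4a bond between the carbonyl carbon and ring A of the chromanone is the disconnection on which the route rests. The key step is a Parham cycloacylation: bromine–lithium exchange at C4a of an open-chain (S)-3-aryl-3-aryloxy Weinreb amide gives an aryllithium that attacks the C4 amide carbonyl and closes pyranone ring C in one operation, with the C2 stereocentre already in place. It exploits the ortho relationship on ring A between C4a and the O1-bearing C8a, C4a also lying para to the C7 oxygen. The precursor comes from Mitsunobu inversion of an (R)-β-hydroxy Weinreb amide, made by asymmetric transfer hydrogenation, with 2-bromo-5-silyloxyphenol.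

Key step: step 6

Remark on the chemistry: flavanone numbering is used (O1, C2, C3, C4, C4a, C5 to C8, C8a; ring A is the benzo ring, ring C the pyranone); C2 of the target is S; "geranyl" means (2E)-3,7-dimethylocta-2,6-dien-1-yl; compounds 1, 2, 4 and 7 are taken as commercial.

Step 1
Reactants: 1 methyl 4-hydroxybenzoate; 2 geranyl bromide
Product: 3 methyl 4-(geranyloxy)benzoate
Conditions: K2CO3, DMF, rt
Reagents that add atoms: none
Why: Williamson ether synthesis, in which the phenoxide of 1 displaces bromide from the primary allylic carbon of 2 by SN2, so the E alkene geometry is kept and the soft oxygen nucleophile in DMF favours O-alkylation and SN2 over SN2′.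

Step 2
Reactants: 3 methyl 4-(geranyloxy)benzoate; 4 N-methoxy-N-methylacetamide
Product: 5 3-[4-(geranyloxy)phenyl]-N-methoxy-N-methyl-3-oxopropanamide
Conditions: 4, LiN(i-Pr)2 (2.2 equiv), THF, −78 °C; then 3, −78 to 0 °C; aq. NH4Cl
Reagents that add atoms: none
Why: Crossed Claisen condensation, in which the lithium enolate of 4 is acylated by the non-enolisable benzoate 3 and the product is at once deprotonated to its stabilised enolate, which drives the condensation and shields both carbonyl groups until the quench.

Step 3
Reactants: 5 3-[4-(geranyloxy)phenyl]-N-methoxy-N-methyl-3-oxopropanamide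
Product: 6 (3R)-3-[4-(geranyloxy)phenyl]-3-hydroxy-N-methoxy-N-methylpropanamide
Conditions: RuCl[(R,R)-TsDPEN](p-cymene) (1 mol%), HCO2H/Et3N (5:2), DMF, 35 °C
Reagents that add atoms: none
Why: Noyori-type asymmetric transfer hydrogenation of an aryl ketone, in which the (R,R)-TsDPEN ruthenium hydride delivers hydrogen to the ketone face fixed by the CH/π contact between the aryl ring and the p-cymene ligand, the sense that gives (R)-1-arylethanols, so the new carbinol centre should be R, while the isolated alkenes, the allyl aryl ether and the N–O bond are not reduced by this catalyst.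

Step 4
Reactants: 7 4-bromoresorcinol (4-bromobenzene-1,3-diol)
Product: 8 2-bromo-5-(triisopropylsilyloxy)phenol
Conditions: i-Pr3SiCl (1.0 equiv), imidazole, CH2Cl2, 0 °C
Reagents that add atoms: triisopropylsilyl chloride, CC(C)[Si](Cl)(C(C)C)C(C)C
Why: Silyl ether formation under steric control, in which the bulky silyl chloride should react at the unhindered hydroxyl para to bromine in preference to the hydroxyl flanked by bromine, the minor regioisomer and the bis-silyl ether being removable by chromatography.

Step 5
Reactants: 6 (3R)-3-[4-(geranyloxy)phenyl]-3-hydroxy-N-methoxy-N-methylpropanamide; 8 2-bromo-5-(triisopropylsilyloxy)phenol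
Product: 9 (3S)-3-[2-bromo-5-(triisopropylsilyloxy)phenoxy]-3-[4-(geranyloxy)phenyl]-N-methoxy-N-methylpropanamide
Conditions: PPh3, DIAD, toluene, −20 to 0 °C
Reagents that add atoms: none
Why: Mitsunobu etherification, in which the acidic ortho-bromophenol 8 protonates the betaine and its phenoxide displaces the oxyphosphonium group of 6 by SN2 with inversion, turning the R carbinol into the S aryl ether, while toluene and low temperature disfavour ionisation of the 4-alkoxybenzylic centre and elimination.

Step 6
Reactants: 9 (3S)-3-[2-bromo-5-(triisopropylsilyloxy)phenoxy]-3-[4-(geranyloxy)phenyl]-N-methoxy-N-methylpropanamide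
Product: 12 (2S)-2-[4-(geranyloxy)phenyl]-7-(triisopropylsilyloxy)chroman-4-one, via aryllithium 10 (not isolated), via lithium hemiaminal alkoxide 11 (not isolated)
Conditions: t-BuLi (2.1 equiv), THF, −78 °C; then sat. aq. NH4Cl, −78 °C to rt
Reagents that add atoms: none
Why: Bromine–lithium exchange at C4a should outrun any deprotonation or carbonyl addition by tert-butyllithium at −78 °C (the second equivalent destroys the tert-butyl bromide formed), and the aryllithium 10 then adds to the tethered Weinreb carbonyl, forming the C4–C4a bond and the chelated lithium hemiaminal alkoxide 11, which collapses to the ketone only on the ammonium chloride quench. This is the Parham cyclization in its cycloacylation form, with a Weinreb amide as the internal electrophile. Ring C, the six-membered pyranone, is closed in the 6-exo-trig mode, the carbanion on C4a attacking the trigonal C4 whose C=O bond stays outside the new ring. No stereocentre of the product is created: C2 is carried through because none of its bonds is made or broken, and the transient C4 centre of 11 disappears on collapse. The step needs site selectivity on ring A and chemoselectivity against proton transfer from C3, which would expel the phenoxide by E1cB elimination; the first is fixed by the bromine on C4a, ortho to O1 and para to the C7 silyloxy group, the second by the low temperature, the fast six-membered addition and the Weinreb chelate, which also withholds the base-sensitive flavanone until the mixture is neutral. The silyl ether and the geranyl ether offer no site that should react with an organolithium faster than the exchange at this temperature.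

Step 7
Reactants: 12 (2S)-2-[4-(geranyloxy)phenyl]-7-(triisopropylsilyloxy)chroman-4-one
Product: 13 (2S)-2-[4-(geranyloxy)phenyl]-7-hydroxychroman-4-one (CNP0302343.1)
Conditions: Bu4NF, AcOH (1:1), THF, 0 °C
Reagents that add atoms: none
Why: Fluoride-mediated cleavage of an aryl silyl ether, in which fluoride attacks silicon and the acetic acid buffer protonates the C7 phenoxide as it forms, so no base remains to enolise C3 and open ring C by a retro-oxa-Michael reaction, which should keep C2 intact and leave the geranyl ether alone.

Compound list
1 | methyl 4-hydroxybenzoate | COC(=O)c1ccc(O)cc1 | starting material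
2 | geranyl bromide, (2E)-1-bromo-3,7-dimethylocta-2,6-diene | CC(C)=CCC/C(C)=C/CBr | starting material
3 | methyl 4-(geranyloxy)benzoate | CC(C)=CCC/C(C)=C/COc1ccc(C(=O)OC)cc1 | intermediate
4 | N-methoxy-N-methylacetamide | CC(=O)N(C)OC | starting material
5 | 3-[4-(geranyloxy)phenyl]-N-methoxy-N-methyl-3-oxopropanamide | CC(C)=CCC/C(C)=C/COc1ccc(C(=O)CC(=O)N(C)OC)cc1 | intermediate
6 | (3R)-3-[4-(geranyloxy)phenyl]-3-hydroxy-N-methoxy-N-methylpropanamide | CC(C)=CCC/C(C)=C/COc1ccc([C@H](O)CC(=O)N(C)OC)cc1 | intermediate
7 | 4-bromoresorcinol (4-bromobenzene-1,3-diol) | Oc1ccc(Br)c(O)c1 | starting material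
8 | 2-bromo-5-(triisopropylsilyloxy)phenol | Oc1cc(O[Si](C(C)C)(C(C)C)C(C)C)ccc1Br | intermediate
9 | (3S)-3-[2-bromo-5-(triisopropylsilyloxy)phenoxy]-3-[4-(geranyloxy)phenyl]-N-methoxy-N-methylpropanamide | CC(C)=CCC/C(C)=C/COc1ccc([C@H](CC(=O)N(C)OC)Oc2cc(O[Si](C(C)C)(C(C)C)C(C)C)ccc2Br)cc1 | intermediate
10 | aryllithium from 9, lithium in place of bromine on C4a, (3S) | CC(C)=CCC/C(C)=C/COc1ccc([C@H](CC(=O)N(C)OC)Oc2cc(O[Si](C(C)C)(C(C)C)C(C)C)ccc2[Li])cc1 | intermediate
11 | lithium hemiaminal alkoxide, (2S)-2-[4-(geranyloxy)phenyl]-4-lithiooxy-4-[methoxy(methyl)amino]-7-(triisopropylsilyloxy)chroman, C4 unassigned | CC(C)=CCC/C(C)=C/COc1ccc([C@@H]2CC(O[Li])(N(C)OC)c3ccc(O[Si](C(C)C)(C(C)C)C(C)C)cc3O2)cc1 | intermediate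
12 | (2S)-2-[4-(geranyloxy)phenyl]-7-(triisopropylsilyloxy)chroman-4-one | CC(C)=CCC/C(C)=C/COc1ccc([C@@H]2CC(=O)c3ccc(O[Si](C(C)C)(C(C)C)C(C)C)cc3O2)cc1 | intermediate
13 | (2S)-2-[4-(geranyloxy)phenyl]-7-hydroxychroman-4-one (CNP0302343.1) | CC(C)=CCC/C(C)=C/COc1ccc([C@@H]2CC(=O)c3ccc(O)cc3O2)cc1 | target

Total step count: 7. Longest linear sequence: 6 (steps 1, 2, 3, 5, 6, 7).

Steps most likely to fail

Step 5 (Mitsunobu etherification). The oxyphosphonium leaving group sits on a 4-alkoxybenzylic carbon, so ionisation may compete with direct displacement and erode the enantiomeric purity, and loss of a C3 proton may lead to elimination. The fallback sets the stereocentre by C–H instead of C–O bond formation. It sets out from keto amide 5: enol tosylation (TsCl, N-methylimidazole, LiOH, CH2Cl2) should give the Z enol tosylate (2Z)-3-[4-(geranyloxy)phenyl]-N-methoxy-N-methyl-3-(tosyloxy)prop-2-enamide F1. Addition–elimination of phenol 8 (Cs2CO3, DMF) should then replace the tosylate with retention of alkene geometry, giving the β-aryloxy acrylamide (2Z)-3-[2-bromo-5-(triisopropylsilyloxy)phenoxy]-3-[4-(geranyloxy)phenyl]-N-methoxy-N-methylprop-2-enamide F2. Asymmetric hydrogenation of its enol ether double bond ([Rh(cod)2]BF4, a chiral ferrocenyl bisphosphine of the Walphos or Josiphos family, H2, MeOH, rt, the ligand enantiomer that gives the S product being chosen in a screen) comes back to the route at 9. The aryl bromide and the isolated trisubstituted alkenes are expected to survive a cationic rhodium bisphosphine catalyst.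

Step 6 (Parham cycloacylation). The aryllithium may take a proton from C3 or from the benzylic C2–H instead of adding to the amide, after which the amide enolate would expel the phenoxide by E1cB elimination; tert-butyllithium may also attack the amide before the exchange is complete. The fallback makes the same C4–C4a bond by nickel-catalysed reductive coupling at the aldehyde oxidation level, without a strong base. It sets out from 9: reduction of the Weinreb amide with i-Bu2AlH (THF, −78 °C) should give the aldehyde (3S)-3-[2-bromo-5-(triisopropylsilyloxy)phenoxy]-3-[4-(geranyloxy)phenyl]propanal F3, used crude at once. Intramolecular reductive addition of the aryl bromide to the aldehyde (NiBr2(dme), a bipyridine-type ligand, Zn, DMA, rt) should give the flavan-4-ol (2S)-2-[4-(geranyloxy)phenyl]-7-(triisopropylsilyloxy)chroman-4-ol F4 as a mixture of C4 epimers. Oxidation with Dess–Martin periodinane (NaHCO3, CH2Cl2) removes the C4 stereocentre and comes back to the route at 12.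

Step 2 (Claisen condensation). The amide enolate may condense with itself or decompose on warming faster than it is acylated by the electron-rich, sluggish benzoate. The fallback uses acylketene aminolysis instead of enolate acylation. It sets out from 3: saponification (LiOH, THF/MeOH/H2O) should give 4-(geranyloxy)benzoic acid F5. Coupling with Meldrum's acid (EDC·HCl, DMAP, CH2Cl2) should give the acyl Meldrum's acid 5-{[4-(geranyloxy)phenyl](hydroxy)methylidene}-2,2-dimethyl-1,3-dioxane-4,6-dione F6. Heating with N,O-dimethylhydroxylamine hydrochloride and Et3N (toluene, 80 °C) should open it through the acylketene and come back to the route at 5.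

Further compounds
F1 | step 5 | (2Z)-3-[4-(geranyloxy)phenyl]-N-methoxy-N-methyl-3-{[(4-methylphenyl)sulfonyl]oxy}prop-2-enamide | CC(C)=CCC/C(C)=C/COc1ccc(/C(OS(=O)(=O)c2ccc(C)cc2)=C/C(=O)N(C)OC)cc1
F2 | step 5 | (2Z)-3-[2-bromo-5-(triisopropylsilyloxy)phenoxy]-3-[4-(geranyloxy)phenyl]-N-methoxy-N-methylprop-2-enamide | CC(C)=CCC/C(C)=C/COc1ccc(/C(Oc2cc(O[Si](C(C)C)(C(C)C)C(C)C)ccc2Br)=C/C(=O)N(C)OC)cc1
F3 | step 6 | (3S)-3-[2-bromo-5-(triisopropylsilyloxy)phenoxy]-3-[4-(geranyloxy)phenyl]propanal | CC(C)=CCC/C(C)=C/COc1ccc([C@H](CC=O)Oc2cc(O[Si](C(C)C)(C(C)C)C(C)C)ccc2Br)cc1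
F4 | step 6 | (2S)-2-[4-(geranyloxy)phenyl]-7-(triisopropylsilyloxy)chroman-4-ol, C4 epimers | CC(C)=CCC/C(C)=C/COc1ccc([C@@H]2CC(O)c3ccc(O[Si](C(C)C)(C(C)C)C(C)C)cc3O2)cc1
F5 | step 2 | 4-(geranyloxy)benzoic acid | CC(C)=CCC/C(C)=C/COc1ccc(C(=O)O)cc1
F6 | step 2 | 5-{[4-(geranyloxy)phenyl](hydroxy)methylidene}-2,2-dimethyl-1,3-dioxane-4,6-dione | CC(C)=CCC/C(C)=C/COc1ccc(C(O)=C2C(=O)OC(C)(C)OC2=O)cc1
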